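## Structural features

CNP0154047.1 has nine rings, five of them in one fused core: a central benzene (ring C) with a single remaining CH, two 2,3-dihydrofurans fused to it (furan A and furan B), and a seven-membered carbocycle that also contains two adjacent carbons of a resorcinol ring (ring B). Furan A carries a 4-hydroxyphenyl group at C2 and a 3,5-dihydroxyphenyl group at C3. Furan B carries a 4-hydroxyphenyl group at C2, and its C3 is the doubly benzylic carbon that joins ring C to C6 of ring B. The seven-membered ring is completed by a CH2 group on the ring C carbon between the two furans and by a diarylmethine on C1 of ring B that bears a 2,4-dihydroxyphenyl group. There are five stereocentres, all R: the contiguous trans pair C2/C3 of furan A, the contiguous trans pair C2/C3 of furan B, and the methine, whose aryl group is cis to H-3 of furan B across the seven-membered ring. The methine is not adjacent to C3 of furan B, and the furan A pair is insulated from the other three centres by the flat ring C. The fragile parts are the benzylic C2–O bonds of the dihydrofurans (acid opening through a quinone methide, hydrogenolysis), the doubly benzylic C3–H bonds (dehydrogenation to benzofurans) and eight electron-rich phenols. The real difficulty is closing a seven-membered ring at a crowded doubly benzylic carbon of a nearly fully substituted arene while setting three stereochemical units that barely communicate. The key step exploits the bond from C3 of furan B to C6 of ring B: a 2-arylbenzofuran C2=C3 bond on ring C can take the ring B aryl group at C3 and hydrogen at C2 on the same face, which gives the seven-membered ring and the trans pair of furan B together.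

## Logic of the disconnections

28 from 27. Only the eight aryl O–CH3 bonds are cut. Methyl ethers survive organomagnesium reagents, strong base, palladium, iridium and dilute acid, so no phenol has to be handled before the last step. The forward step must cleave eight ethers without lasting damage to either benzylic C2–O bond.

27 from 21 and 24. Furan A is removed whole by cutting its O–C2 and C2–C3 bonds. This leaves a quinone methide on ring C (25, stored as 21) and a one-carbon 4-methoxybenzylidene donor (26, from 24). The cut is placed here because the furan A stereocentres are remote from the others, so they are best made last by a reagent that carries its own chirality. One ring, two stereocentres and two aryl groups are removed at once. The forward step needs face-selective addition of 26 to 25 and trans ring closure. 24 comes from 22 and 23 by cutting the S–CH2 bond.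

21 from 19 and 20. The bond from C5 of ring C to the future C3 of furan A is cut, together with the C–S bond. C5 is ortho to the free hydroxyl and para to the furan B oxygen, so it is the most nucleophilic carbon of 19, and the aryl-bearing carbon can come from an aldehyde. The forward step must attack C5 and not C7 or another electron-rich ring.

19 from 18. The acetal O–CH2 bond is cut. The ring C oxygen must be the only phenol that is ever free, so it carries the one protecting group that is not a methyl ether.

18 from 17 (key step). The bond between C3 of furan B and C6 of ring B is cut, together with the C2–H bond of furan B. This opens the seven-membered ring at its fusion carbon and turns the acid-labile dihydrofuran back into a robust benzofuran; bromine marks the bond site on ring B. One ring and two stereocentres are removed, leaving a single stereocentre. The forward step needs 7-exo arylpalladation of an aromatic C2=C3 bond that is faster than reduction of the arylpalladium, with face selection by the methine.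

17 from 16. The two C–H bonds across the former alkene are cut. The methine has no neighbouring functional group, so hydrogenation of an unfunctionalised trisubstituted alkene is the direct way to set it. The alkene must be one geometric isomer, because the face attacked by the catalyst depends on which aryl group is cis to the vinylic hydrogen.

16 from 14 and 15. The bond from the alkene carbon to the 2,4-dimethoxyphenyl ring is cut. Coupling to an enol triflate of fixed geometry gives one alkene isomer; dehydration of a tertiary alcohol would give both, and the two would lead to opposite enantiomers in the hydrogenation. The forward step must react at C–OTf and leave the C–Br bond of ring B alone.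

14 from 12, 12 from 11, 11 from 8 and 9. The enol C–O bond is cut, the oxidation level adjusted, and then the bond between the benzylic CH2 of ring C and the carbonyl carbon on ring B is cut. This separates the ring C benzofuran (nucleophile 10, from 8) from ring B (9). The forward steps need an organomagnesium addition that spares C–Br and an enolate of one geometry.

8 from 6 from 5. The C–Cl and acetal O–C bonds are cut. The only demand is to distinguish the phenol from the primary alcohol.

5 from 2 and 3, 2 from 1. Furan B is cut at O–C2 and at the aryl–alkyne bond, then the C–I bond is cut. This leaves a commercial resorcinol and a commercial alkyne. The demand is iodination next to the CH2OH group and not between the two hydroxyls.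

## Other disconnections considered

Alternative 1: The cut is at the two C3–aryl bonds (C3 of furan A to its 3,5-dioxyphenyl ring, C3 of furan B to ring B), made while both heterocycles are still six-membered lactones.
- **Forward key step:** the linear bis-coumarin A1 would take up two 3,5-dimethoxyphenyl groups from an arylboron partner under Rh(acac)(C2H4)2 (monovalent rhodium) and (R)-SEGPHOS or its antipode, giving the twofold-symmetric bis(4-aryl-dihydrocoumarin) A2.
- **In favour:** asymmetric 1,4-addition of arylrhodium species to coumarins is dependable and catalyst-controlled. It would set both C3 centres with the same sense in one operation, which fits the target because both are R.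
- **Against:** A2 contains no dihydrofuran. Each lactone must lose a carbon and then receive its 4-oxyphenyl group at C2. The addition must reach two positions flanking a substituted ring C carbon. Ring B is still a free aryl group, so the seven-membered ring and the methine remain, most likely by a cationic closure with substrate control only.
- **Structure:** the alternative is better for furan A, whose C3 it sets by a catalyst instead of a late chiral reagent, and it uses the hidden twofold symmetry of the two furans. The chosen plan is better for the seven-membered ring, which its key step closes together with furan B.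
- **Mechanism:** the alternative's key step is established chemistry and the chosen one is not; this is a clear point for the alternative.
- **Step economy:** the alternative is worse. Its key step forms two bonds but no ring, and ring contraction, two C2 arylations and the seven-ring closure follow, against five steps after the chosen key step.

Alternative 2: The cut is at the C2–C3 bond of both dihydrofurans.
- **Forward key step:** the bis(aryldiazoacetate) A3 with Rh2(S-PTTL)4 (divalent rhodium) or its antipode would insert each carbene into the neighbouring 4-methoxybenzylic ether C–H bond, giving the bis(cis-2-aryl-3-methoxycarbonyl-dihydrofuran) A4.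
- **In favour:** both dihydrofurans and four stereocentres arise in one catalyst-controlled step. The 4-methoxyphenyl groups enter as plain benzyl ethers, and the cis esters can be epimerised at C3 to trans.
- **Against:** C3 carries an ester where the target has an aryl group, and turning each ester into an aryl ring (one of them ring B) has no short solution. A3 is a hexasubstituted arene with two diazo groups flanking the CH2 substituent, hard and hazardous to make. The seven-membered ring is not addressed.
- **Structure:** the alternative is better in rings and stereocentres per step (two and four against one and two). It is equal in how reliably trans geometry is reached (epimerisation there, syn addition here). It leaves the wrong substituent at C3.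
- **Mechanism:** carbene C–H insertion under catalyst control is a known reaction type; on certainty the alternative is better.
- **Step economy:** the ester-to-aryl detour on both sides plus a separate seven-ring closure make it clearly longer.

Alternative 3: The cut is at both C2–aryl bonds.
- **Forward key step:** the diacid A5, converted in the flask into its bis(N-acyloxyphthalimide), would be reduced at the cathode with NiCl2(dme) (divalent nickel precatalyst) and 4,4'-di-tert-butyl-2,2'-bipyridine in the presence of an aryl iodide partner, giving the bis(trans-2,3-diaryl-dihydrofuran) A6.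
- **In favour:** both 4-oxyphenyl groups are introduced late and convergently. The C2 radical is planar, so the configuration of the acid does not matter, and capture trans to the C3 aryl group is expected. A6 already holds both furans, their four stereocentres and a protected CH2OH handle.
- **Against:** the C3 centres must already be present in A5, so the stereochemical problem is moved and not solved. The α-oxygenated radical next to an electron-rich ring may be reduced or oxidised instead of captured, and this must succeed twice. After A6 the seven-membered ring and the methine are still to be built, with substrate control alone, at a CH2 carbon wedged between two C3 aryl groups.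
- **Structure:** the alternative is equal to the chosen plan in the source of trans geometry (intrinsic to the mechanism in both) and better in convergence. It is worse in that the methine is set last without a catalyst, whereas the chosen plan sets it first and uses it to steer the ring closure.
- **Mechanism:** nickel-mediated decarboxylative arylation belongs to a known class, so the alternative is equal or better in certainty.
- **Step economy:** two bonds and no ring in the key step, and a longer route overall.

Key step: step 10

Assumption: the chiral iridium catalyst (step 9) and the sulfonium salt 24 (step 14) are both available as either antipode, and in each step whichever one delivers the drawn configuration is used.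

## Route

Step 1
Reactants: 1 3,5-dihydroxybenzyl alcohol
Product: 2 3,5-dihydroxy-2-iodobenzyl alcohol
Conditions: NIS (1.0 equiv), MeCN, 0 °C, dark
Reagents that add atoms: N-iodosuccinimide (O=C1CCC(=O)N1I)
Why: Electrophilic aromatic iodination of a resorcinol; under neutral kinetic conditions iodine should enter ortho to one hydroxyl and para to the other (next to the CH2OH group) and not between the hydroxyls, and one equivalent at low temperature limits di-iodination.

Step 2
Reactants: 2 3,5-dihydroxy-2-iodobenzyl alcohol, 3 4-ethynylanisole
Product: 5 4-(hydroxymethyl)-2-(4-methoxyphenyl)benzofuran-6-ol, via ortho-alkynylphenol 4 (not isolated)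
Conditions: PdCl2(PPh3)2 (3 mol %), CuI (6 mol %), Et3N, DMF, 25 → 60 °C
Reagents that add atoms: none
Why: Sonogashira coupling at the C–I bond, then 5-endo-dig addition of the neighbouring phenol to the alkyne in the same flask (heteroannulation of ortho-iodophenols) should give the 2-arylbenzofuran; the more acidic phenol cyclises in preference to the benzylic alcohol.

Step 3
Reactants: 5 4-(hydroxymethyl)-2-(4-methoxyphenyl)benzofuran-6-ol
Product: 6 [6-(methoxymethoxy)-2-(4-methoxyphenyl)benzofuran-4-yl]methanol
Conditions: MOMCl (1.1 equiv), K2CO3, acetone, 0 → 25 °C
Reagents that add atoms: chloromethyl methyl ether (COCCl)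
Why: Williamson-type O-alkylation; K2CO3 deprotonates only the phenol, so the acetal goes on the ring oxygen and the primary alcohol stays free.

Step 4
Reactants: 6 [6-(methoxymethoxy)-2-(4-methoxyphenyl)benzofuran-4-yl]methanol
Product: 8 4-(chloromethyl)-6-(methoxymethoxy)-2-(4-methoxyphenyl)benzofuran, via benzylic mesylate 7 (not isolated)
Conditions: MsCl, Et3N, CH2Cl2, 0 °C; then LiCl, DMF, 25 °C
Reagents that add atoms: methanesulfonyl chloride (CS(=O)(=O)Cl), in 7 only; lithium chloride ([Li+].[Cl-])
Why: Sulfonylation then SN2 displacement by chloride at a primary benzylic carbon; the medium stays basic to neutral, so the acetal is safe, and the chloride is preferred to the bromide to limit Wurtz coupling in step 5.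

Step 5
Reactants: 8 4-(chloromethyl)-6-(methoxymethoxy)-2-(4-methoxyphenyl)benzofuran, 9 2-bromo-4,6-dimethoxybenzaldehyde
Product: 11 racemic 1-(2-bromo-4,6-dimethoxyphenyl)-2-[6-(methoxymethoxy)-2-(4-methoxyphenyl)benzofuran-4-yl]ethanol, via benzylic Grignard reagent 10 (not isolated)
Conditions: Mg turnings, 2-MeTHF, 0 °C (slow addition of 8); then 9, THF, −78 → 0 °C; aq NH4Cl
Reagents that add atoms: magnesium ([Mg]), in 10 only
Why: Grignard formation and 1,2-addition to an aldehyde; a benzylic Grignard reagent should not exchange with an aryl bromide at low temperature, and the carbinol centre is left racemic because step 6 removes it.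

Step 6
Reactants: 11 racemic 1-(2-bromo-4,6-dimethoxyphenyl)-2-[6-(methoxymethoxy)-2-(4-methoxyphenyl)benzofuran-4-yl]ethanol
Product: 12 1-(2-bromo-4,6-dimethoxyphenyl)-2-[6-(methoxymethoxy)-2-(4-methoxyphenyl)benzofuran-4-yl]ethanone
Conditions: DMP (1,1,1-triacetoxy-1,1-dihydro-1,2-benziodoxol-3(1H)-one), CH2Cl2, 0 → 25 °C
Reagents that add atoms: none
Why: Periodinane oxidation of a secondary benzylic alcohol under near-neutral conditions; the acetal, the aryl bromide and the benzofuran should be untouched.

Step 7
Reactants: 12 1-(2-bromo-4,6-dimethoxyphenyl)-2-[6-(methoxymethoxy)-2-(4-methoxyphenyl)benzofuran-4-yl]ethanone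
Product: 14 (Z)-1-(2-bromo-4,6-dimethoxyphenyl)-2-[6-(methoxymethoxy)-2-(4-methoxyphenyl)benzofuran-4-yl]ethenyl trifluoromethanesulfonate, via potassium Z-enolate 13 (not isolated)
Conditions: KN(SiMe3)2, THF, −78 °C; then PhNTf2, −78 → 0 °C
Reagents that add atoms: potassium bis(trimethylsilyl)amide ([K+].C[Si](C)(C)[N-][Si](C)(C)C), in 13 only; N-phenylbis(trifluoromethanesulfonimide) (O=S(=O)(N(c1ccccc1)S(=O)(=O)C(F)(F)F)C(F)(F)F)
Why: Enolisation at the only acidic position and O-sulfonylation; the enolate should form with the ring C aryl group cis to oxygen, because the other geometry pushes it against the di-ortho-substituted ring B, so one geometric isomer of the triflate is expected.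

Step 8
Reactants: 14 (Z)-enol triflate, 15 2,4-dimethoxyphenylboronic acid
Product: 16 4-[(E)-2-(2-bromo-4,6-dimethoxyphenyl)-2-(2,4-dimethoxyphenyl)ethenyl]-6-(methoxymethoxy)-2-(4-methoxyphenyl)benzofuran
Conditions: Pd(PPh3)4 (5 mol %), K3PO4, 1,4-dioxane–H2O, 70 °C
Reagents that add atoms: none
Why: Suzuki–Miyaura coupling with retention of alkene geometry; with a triphenylphosphine catalyst the alkenyl C–OTf bond should undergo oxidative addition well before the hindered, electron-rich aryl C–Br bond.

Step 9
Reactants: 16 (E)-triarylethylene
Product: 17 4-[(2R)-2-(2-bromo-4,6-dimethoxyphenyl)-2-(2,4-dimethoxyphenyl)ethyl]-6-(methoxymethoxy)-2-(4-methoxyphenyl)benzofuran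
Conditions: H2 (50 bar), [Ir(cod)(tBu-PHOX)][B(C6H3(CF3)2)4] (2 mol %; the ligand enantiomer that gives the R methine), CH2Cl2, 25 °C
Reagents that add atoms: none
Why: Iridium-catalysed asymmetric hydrogenation of an unfunctionalised trisubstituted alkene with a cationic P,N-ligand complex (monovalent iridium precatalyst); hydrogen must reach the Si face of the diaryl carbon of the geometrically pure E alkene, a face fixed by which substituent is cis to the vinylic hydrogen, and this sets the methine as R; aryl bromide, benzofuran and acetal should not be reduced by this catalyst at room temperature.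

Step 10
Reactants: 17 4-[(2R)-2-(2-bromo-4,6-dimethoxyphenyl)-2-(2,4-dimethoxyphenyl)ethyl]-6-(methoxymethoxy)-2-(4-methoxyphenyl)benzofuran
Product: 18 seven-ring and furan B core as its methoxymethyl ether: ring C bearing OCH2OCH3; trans-(2R,3R)-2-(4-methoxyphenyl)-2,3-dihydrofuran B whose C3 is bonded to C6 of the dimethoxy ring B; seven-membered ring completed by CH2–CH(2,4-dimethoxyphenyl) with R methine; H-3 cis to that aryl group
Conditions: Pd(OAc)2 (10 mol %), P(t-Bu)3·HBF4 (20 mol %), HCO2Na (2.5 equiv, added over 6 h), DMF, 100 °C, 0.01 M
Reagents that add atoms: none
Why: Proposed new method: Pd(OAc)2 is reduced by phosphine and formate to zerovalent palladium, which inserts into the C–Br bond of ring B; the arylpalladium bromide then adds syn across the benzofuran C2=C3 bond, aryl to C3 and palladium to C2, and this 7-exo-trig carbopalladation closes the seven-membered ring and removes the furan aromaticity. The benzylic, oxygen-bearing alkylpalladium at C2 has no syn β-hydrogen (H-3 is anti and the anisyl ipso carbon has none), so it should persist until bromide is exchanged for formate, CO2 is lost and C–H reductive elimination occurs with retention. The closest known reaction type is the palladium-catalysed intramolecular dearomative reductive Heck cyclisation of indoles and benzofurans with formate, established for five- and six-membered rings; the seven-membered case is the extension proposed here. C2 of furan B: ring B and the new H-2 arrive on the same face (syn addition, retentive hydride transfer), so H-2 and H-3 are trans and the anisyl group is trans to ring B (2R,3R). C3 of furan B: the benzofuran face is chosen by the preset methine through the three-atom tether; in the boat-like transition state the methine hydrogen should lie near the plane of ring B beside its methoxy group while the 2,4-dimethoxyphenyl group points away from the ligated palladium, which should put H-3 cis to that aryl group. The step needs ring closure to outrun formate reduction of the arylpalladium and base-assisted re-aromatising C–H arylation; a bulky electron-rich phosphine, slow addition of HCO2Na and high dilution are meant to secure this, and the 2-aryl group stabilises the C2–Pd intermediate as a benzyl species. If the substrate bias at C3 is not enough, a chiral bisphosphine of matched sense such as (R)- or (S)-BINAP replaces P(t-Bu)3.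

Step 11
Reactants: 18 seven-ring and furan B core as its methoxymethyl ether
Product: 19 the corresponding ring C phenol
Conditions: HCl (2 M aq), MeOH–THF, 40 °C
Reagents that add atoms: none
Why: Acid-catalysed acetal exchange frees the single ring C phenol; the methyl ethers are inert, and the trans-dihydrofuran should tolerate dilute acid because opening at C2 is reversible and leads back to the same trans isomer.

Step 12
Reactants: 19 ring C phenol, 20 3,5-dimethoxybenzaldehyde
Product: 21 phenol 19 carrying a (3,5-dimethoxyphenyl)(4-methylbenzenesulfonyl)methyl group at C5 of ring C (ortho to the hydroxyl), both epimers at the new carbon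
Conditions: p-TolSO2H (1.5 equiv), p-TsOH·H2O (10 mol %), CH2Cl2, 25 °C
Reagents that add atoms: p-toluenesulfinic acid (Cc1ccc(S(=O)O)cc1)
Why: Three-component Friedel–Crafts-type hydroxyalkylation with sulfinate capture, the standard entry to quinone methide precursors from sesamol-type phenols and naphthols; the electrophile should attack C5, ortho to the hydroxyl and para to the furan B oxygen, and the sulfonyl-bearing centre is erased in step 14.

Step 13
Reactants: 22 isothiocineole (4,7,7-trimethyl-6-thiabicyclo[3.2.1]octane, single enantiomer derived from limonene, methyl cis to the sulfur bridge), 23 4-methoxybenzyl bromide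
Product: 24 S-(4-methoxybenzyl)isothiocineolium trifluoromethanesulfonate
Conditions: LiOTf, CH2Cl2–H2O, 25 °C
Reagents that add atoms: lithium trifluoromethanesulfonate ([Li+].[O-]S(=O)(=O)C(F)(F)F)
Why: S-alkylation of a sulfide by a reactive benzylic bromide with exchange to the non-nucleophilic triflate, which holds the equilibrium on the side of the salt; the benzyl group should take the less hindered lone pair of sulfur.

Step 14
Reactants: 21 ring C sulfone, 24 S-(4-methoxybenzyl)isothiocineolium trifluoromethanesulfonate (the enantiomer that furnishes the required 2R,3R configuration of furan A)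
Product: 27 octa-O-methyl ether of the target, via ortho-quinone methide 25 (not isolated), via sulfonium ylide 26 (not isolated)
Conditions: Cs2CO3 (3 equiv), MeCN–CH2Cl2, 0 → 25 °C
Reagents that add atoms: none
Why: Formal [4+1] annulation of an ortho-quinone methide with a sulfur ylide: base expels sulfinate from 21 and deprotonates 24, the ylide carbon adds to the exocyclic carbon of 25, and the phenoxide displaces the sulfide with inversion. The chiral sulfide should fix the attacking face of the ylide carbon (C2 of furan A, R) and the anti approach of the two aryl groups should fix C3 (R), so furan A forms trans under reagent control that overrides the weak bias of the distant stereocentres.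

Step 15
Reactants: 27 octa-O-methyl ether of the target
Product: 28 CNP0154047.1
Conditions: BBr3 (24 equiv), CH2Cl2, −78 → 0 °C; then MeOH, H2O
Reagents that add atoms: none
Why: Lewis-acid cleavage of all eight aryl methyl ethers (bromide attacks methyl); both dihydrofurans are already the thermodynamic trans isomers at C2, so reversible C2–O ionisation cannot change them, and C3 and the methine have no path to epimerise.

## Compound list

1 | 3,5-dihydroxybenzyl alcohol | OCc1cc(O)cc(O)c1 | starting material
2 | 3,5-dihydroxy-2-iodobenzyl alcohol | OCc1cc(O)cc(O)c1I | intermediate
3 | 4-ethynylanisole | COc1ccc(C#C)cc1 | starting material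
4 | 5-(hydroxymethyl)-4-[(4-methoxyphenyl)ethynyl]benzene-1,3-diol (not isolated) | OCc1cc(O)cc(O)c1C#Cc1ccc(OC)cc1 | intermediate
5 | 4-(hydroxymethyl)-2-(4-methoxyphenyl)benzofuran-6-ol | OCc1cc(O)cc2oc(-c3ccc(OC)cc3)cc12 | intermediate
6 | [6-(methoxymethoxy)-2-(4-methoxyphenyl)benzofuran-4-yl]methanol | COCOc1cc(CO)c2cc(-c3ccc(OC)cc3)oc2c1 | intermediate
7 | [6-(methoxymethoxy)-2-(4-methoxyphenyl)benzofuran-4-yl]methyl methanesulfonate (not isolated) | COCOc1cc(COS(C)(=O)=O)c2cc(-c3ccc(OC)cc3)oc2c1 | intermediate
8 | 4-(chloromethyl)-6-(methoxymethoxy)-2-(4-methoxyphenyl)benzofuran | COCOc1cc(CCl)c2cc(-c3ccc(OC)cc3)oc2c1 | intermediate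
9 | 2-bromo-4,6-dimethoxybenzaldehyde | O=Cc1c(Br)cc(OC)cc1OC | starting material
10 | {[6-(methoxymethoxy)-2-(4-methoxyphenyl)benzofuran-4-yl]methyl}magnesium chloride (not isolated) | COCOc1cc(C[Mg]Cl)c2cc(-c3ccc(OC)cc3)oc2c1 | intermediate
11 | 1-(2-bromo-4,6-dimethoxyphenyl)-2-[6-(methoxymethoxy)-2-(4-methoxyphenyl)benzofuran-4-yl]ethanol, racemic | COCOc1cc(CC(O)c2c(OC)cc(OC)cc2Br)c2cc(-c3ccc(OC)cc3)oc2c1 | intermediate
12 | 1-(2-bromo-4,6-dimethoxyphenyl)-2-[6-(methoxymethoxy)-2-(4-methoxyphenyl)benzofuran-4-yl]ethanone | COCOc1cc(CC(=O)c2c(OC)cc(OC)cc2Br)c2cc(-c3ccc(OC)cc3)oc2c1 | intermediate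
13 | potassium (Z)-enolate of 12, ring C aryl group cis to O (not isolated) | COCOc1cc(/C=C(\[O-])c2c(OC)cc(OC)cc2Br)c2cc(-c3ccc(OC)cc3)oc2c1.[K+] | intermediate
14 | (Z)-1-(2-bromo-4,6-dimethoxyphenyl)-2-[6-(methoxymethoxy)-2-(4-methoxyphenyl)benzofuran-4-yl]ethenyl trifluoromethanesulfonate | COCOc1cc(/C=C(\OS(=O)(=O)C(F)(F)F)c2c(OC)cc(OC)cc2Br)c2cc(-c3ccc(OC)cc3)oc2c1 | intermediate
15 | 2,4-dimethoxyphenylboronic acid | COc1ccc(B(O)O)c(OC)c1 | starting material
16 | 4-[(E)-2-(2-bromo-4,6-dimethoxyphenyl)-2-(2,4-dimethoxyphenyl)ethenyl]-6-(methoxymethoxy)-2-(4-methoxyphenyl)benzofuran | COCOc1cc(/C=C(\c2ccc(OC)cc2OC)c2c(OC)cc(OC)cc2Br)c2cc(-c3ccc(OC)cc3)oc2c1 | intermediate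
17 | 4-[(2R)-2-(2-bromo-4,6-dimethoxyphenyl)-2-(2,4-dimethoxyphenyl)ethyl]-6-(methoxymethoxy)-2-(4-methoxyphenyl)benzofuran (precursor of the key step) | COCOc1cc2oc(-c3ccc(OC)cc3)cc2c(C[C@H](c2ccc(OC)cc2OC)c2c(OC)cc(OC)cc2Br)c1 | intermediate
18 | seven-ring and furan B core as its methoxymethyl ether; furan B (2R,3R) trans, methine R | COCOc1cc2c3c(c1)C[C@H](c1ccc(OC)cc1OC)c1c(OC)cc(OC)cc1[C@H]3[C@H](c1ccc(OC)cc1)O2 | intermediate
19 | ring C phenol of the seven-ring and furan B core | Oc1cc2c3c(c1)C[C@H](c1ccc(OC)cc1OC)c1c(OC)cc(OC)cc1[C@H]3[C@H](c1ccc(OC)cc1)O2 | intermediate
20 | 3,5-dimethoxybenzaldehyde | COc1cc(C=O)cc(OC)c1 | starting material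
21 | phenol 19 with a (3,5-dimethoxyphenyl)(4-methylbenzenesulfonyl)methyl group at C5 of ring C; sulfonyl-bearing carbon as both epimers | Oc1cc2c3c(c1C(c1cc(OC)cc(OC)c1)S(=O)(=O)c1ccc(C)cc1)C[C@H](c1ccc(OC)cc1OC)c1c(OC)cc(OC)cc1[C@H]3[C@H](c1ccc(OC)cc1)O2 | intermediate
22 | isothiocineole, single enantiomer derived from limonene (written without stereodescriptors here and in 24 and 26) | CC1CCC2CC1SC2(C)C | starting material
23 | 4-methoxybenzyl bromide | COc1ccc(CBr)cc1 | starting material
24 | S-(4-methoxybenzyl)isothiocineolium trifluoromethanesulfonate (configuration at sulfur not specified) | CC1CCC2CC1[S+](Cc1ccc(OC)cc1)C2(C)C.[O-]S(=O)(=O)C(F)(F)F | intermediate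
25 | ortho-quinone methide of ring C with exocyclic 3,5-dimethoxybenzylidene at C5 (alkene geometry not specified; not isolated) | O=C1C=C2O[C@@H](c3ccc(OC)cc3)[C@@H]3c4cc(OC)cc(OC)c4[C@@H](c4ccc(OC)cc4OC)CC(=C23)C1=Cc1cc(OC)cc(OC)c1 | intermediate
26 | 4-methoxybenzylide of the isothiocineolium salt (not isolated) | CC1CCC2CC1[S+]([CH-]c1ccc(OC)cc1)C2(C)C | intermediate
27 | octa-O-methyl ether of the target; furan A (2R,3R) trans, furan B (2R,3R) trans, methine R | COc1ccc([C@@H]2Oc3cc4c5c(c3[C@H]2c2cc(OC)cc(OC)c2)C[C@H](c2ccc(OC)cc2OC)c2c(OC)cc(OC)cc2[C@H]5[C@H](c2ccc(OC)cc2)O4)cc1 | intermediate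
28 | CNP0154047.1 | Oc1ccc([C@@H]2Oc3cc4c5c(c3[C@H]2c2cc(O)cc(O)c2)C[C@H](c2ccc(O)cc2O)c2c(O)cc(O)cc2[C@H]5[C@H](c2ccc(O)cc2)O4)cc1 | target

## Step count and least certain steps

Total: 15 steps. Longest linear sequence: 14 steps (steps 1 to 12, 14 and 15; step 13 is a one-step side branch).

Step 10 (key step, proposed new method).
- **What may go wrong:** hydride transfer from formate to the arylpalladium before the slow seven-membered carbopalladation, so that bromine is lost without ring closure; re-aromatisation by base-assisted loss of H-3 (net C–H arylation); and insufficient face selectivity at C3.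
- **Fallback (known chemistry), from 17 back to 19:** intramolecular direct C–H arylation of benzofuran C3 (Pd(OAc)2, PCy3·HBF4, K2CO3, pivalic acid, DMA, 110 °C), a reaction type known to close seven-membered rings, gives the aromatic benzofuran-fused dibenzocycloheptene F1. The acetal is removed (HCl, MeOH) to give the phenol F2. Ionic hydrogenation (Et3SiH, TFA, CH2Cl2) protonates C3 and delivers hydride to the C2 oxocarbenium ion, and acid equilibration at C2 ends in the trans isomer, 19. The price is that C3 is then set by the face of protonation, so diastereomers may have to be separated.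

Step 14.
- **What may go wrong:** slow ylide formation or addition, so that the quinone methide oligomerises or takes sulfinate back; and a mismatch between the facial preference of the reagent and that of the substrate.
- **Fallback, from 21 back to 27:** two equivalents of 2-lithio-2-(4-methoxyphenyl)-1,3-dithiane (THF, −78 °C) generate the quinone methide and add to it, giving the dithiane adduct F3. Hydrolysis (MeI, CaCO3, aqueous MeCN) gives the α,α-diaryl ketone F4, whose epimers at the future C3 can be separated and interconverted with base, so the wrong one is recycled. NaBH4 gives the alcohol F5. Acid (p-TsOH, CH2Cl2) closes furan A through the 4-methoxybenzyl cation, trans to the C3 aryl group, and gives 27.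

Step 9.
- **What may go wrong:** incomplete hydrogenation of a crowded triarylethylene; erosion of enantioselectivity if the alkene isomerises on the metal; and, under forcing pressure, reduction of the C–Br bond or of the benzofuran.
- **Fallback, from 11 back to 17:** Friedel–Crafts alkylation of 1,3-dimethoxybenzene (in excess) by the ionised benzylic alcohol (Bi(OTf)3 5 mol %, MeNO2, 25 °C) gives the racemic precursor F6. The cation is stabilised by the ortho- and para-methoxy groups of ring B and is attacked by C4 of the arene. F6 is resolved by preparative chromatography on a chiral stationary phase to return 17. Steps 6 to 9 are bypassed at the cost of half the material; if the acetal is lost it is put back as in step 3.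

Step 12.
- **What may go wrong:** attack at C7 (between the two oxygens) or on another electron-rich ring, and addition of a second phenol to the benzhydryl cation.
- **Fallback, from 19 back to 21:** magnesium-mediated ortho-formylation (MgCl2, Et3N, paraformaldehyde, MeCN, reflux) is confined to the positions ortho to the free hydroxyl and allows regioisomers to be separated at a simple stage; it gives the salicylaldehyde F7. 3,5-Dimethoxyphenylmagnesium bromide (2.2 equiv, THF, 0 °C) gives the benzhydrol F8. p-TolSO2H exchanges the benzylic hydroxyl for the sulfonyl group and returns 21.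

Step 1.
- **What may go wrong:** iodination between the two hydroxyls, and di-iodination.
- **Fallback, from 1 back to 5:** both phenols are first converted into methoxymethyl ethers (MOMCl, K2CO3, acetone) to give the bis-acetal F9. NIS then iodinates next to the CH2OH group, the usual site for 3,5-dialkoxybenzyl alcohols, to give the iodide F10. Sonogashira coupling with 3 (PdCl2(PPh3)2, CuI, Et3N) gives the alkyne F11. HCl in MeOH followed by CuI and Et3N removes both acetals and cyclises through 4 to 5.

## Further compounds

F1 | step 10 | benzofuran-fused dibenzocycloheptene from C3–H arylation of 17, methoxymethyl ether, methine R | COCOc1cc2oc(-c3ccc(OC)cc3)c3c2c(c1)C[C@H](c1ccc(OC)cc1OC)c1c(OC)cc(OC)cc1-3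
F2 | step 10 | phenol corresponding to F1 | Oc1cc2oc(-c3ccc(OC)cc3)c3c2c(c1)C[C@H](c1ccc(OC)cc1OC)c1c(OC)cc(OC)cc1-3
F3 | step 14 | phenol 19 with a (3,5-dimethoxyphenyl)[2-(4-methoxyphenyl)-1,3-dithian-2-yl]methyl group at C5 of ring C, both epimers at the new carbon | Oc1cc2c3c(c1C(c1cc(OC)cc(OC)c1)C1(SCCCS1)c1ccc(OC)cc1)C[C@H](c1ccc(OC)cc1OC)c1c(OC)cc(OC)cc1[C@H]3[C@H](c1ccc(OC)cc1)O2
F4 | step 14 | phenol 19 with a 1-(3,5-dimethoxyphenyl)-2-(4-methoxyphenyl)-2-oxoethyl group at C5 of ring C, epimer leading to R at C3 of furan A | Oc1cc2c3c(c1[C@@H](c1cc(OC)cc(OC)c1)C(=O)c1ccc(OC)cc1)C[C@H](c1ccc(OC)cc1OC)c1c(OC)cc(OC)cc1[C@H]3[C@H](c1ccc(OC)cc1)O2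
F5 | step 14 | alcohol from reduction of F4, carbinol configuration not specified | Oc1cc2c3c(c1[C@@H](c1cc(OC)cc(OC)c1)C(O)c1ccc(OC)cc1)C[C@H](c1ccc(OC)cc1OC)c1c(OC)cc(OC)cc1[C@H]3[C@H](c1ccc(OC)cc1)O2
F6 | step 9 | racemic 17 | COCOc1cc2oc(-c3ccc(OC)cc3)cc2c(CC(c2ccc(OC)cc2OC)c2c(OC)cc(OC)cc2Br)c1
F7 | step 12 | phenol 19 with a formyl group at C5 of ring C | Oc1cc2c3c(c1C=O)C[C@H](c1ccc(OC)cc1OC)c1c(OC)cc(OC)cc1[C@H]3[C@H](c1ccc(OC)cc1)O2
F8 | step 12 | phenol 19 with a (3,5-dimethoxyphenyl)hydroxymethyl group at C5 of ring C, both epimers | Oc1cc2c3c(c1C(O)c1cc(OC)cc(OC)c1)C[C@H](c1ccc(OC)cc1OC)c1c(OC)cc(OC)cc1[C@H]3[C@H](c1ccc(OC)cc1)O2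
F9 | step 1 | 3,5-bis(methoxymethoxy)benzyl alcohol | COCOc1cc(CO)cc(OCOC)c1
F10 | step 1 | 2-iodo-3,5-bis(methoxymethoxy)benzyl alcohol | COCOc1cc(OCOC)c(I)c(CO)c1
F11 | step 1 | 2-[(4-methoxyphenyl)ethynyl]-3,5-bis(methoxymethoxy)benzyl alcohol | COCOc1cc(OCOC)c(C#Cc2ccc(OC)cc2)c(CO)c1
A1 | alternative 1 | (2,8-dioxo-2H,8H-pyrano[3,2-g]chromen-5-yl)methyl pivalate, the linear bis-coumarin | O=C1C=Cc2c(COC(=O)C(C)(C)C)c3C=CC(=O)Oc3cc2O1
A2 | alternative 1 | twofold-symmetric bis(4-(3,5-dimethoxyphenyl)-dihydrocoumarin) on ring C | O=C1C[C@H](c4cc(OC)cc(OC)c4)c2c(COC(=O)C(C)(C)C)c3[C@@H](c4cc(OC)cc(OC)c4)CC(=O)Oc3cc2O1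
A3 | alternative 2 | ring C bis(aryldiazoacetate) with two 4-methoxybenzyl ethers and a pivaloyloxymethyl group | COc1ccc(COc2cc(OCc3ccc(OC)cc3)c(C(=[N+]=[N-])C(=O)OC)c(COC(=O)C(C)(C)C)c2C(=[N+]=[N-])C(=O)OC)cc1
A4 | alternative 2 | twofold-symmetric bis(cis-2-(4-methoxyphenyl)-3-methoxycarbonyl-dihydrofuran) on ring C | COc1ccc([C@@H]2Oc3cc4c(c(COC(=O)C(C)(C)C)c3[C@@H]2C(=O)OC)[C@H](C(=O)OC)[C@H](c2ccc(OC)cc2)O4)cc1
A5 | alternative 3 | bis(trans-3-(3,5-dimethoxyphenyl)-dihydrofuran-2-carboxylic acid) on ring C with a triisopropylsilyloxymethyl group | OC(=O)[C@@H]1Oc2cc3c(c(CO[Si](C(C)C)(C(C)C)C(C)C)c2[C@H]1c1cc(OC)cc(OC)c1)[C@@H](c1cc(OC)cc(OC)c1)[C@H](C(=O)O)O3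
A6 | alternative 3 | twofold-symmetric bis(trans-2,3-diaryl-dihydrofuran) on ring C with a triisopropylsilyloxymethyl group | COc1ccc([C@@H]2Oc3cc4c(c(CO[Si](C(C)C)(C(C)C)C(C)C)c3[C@H]2c2cc(OC)cc(OC)c2)[C@@H](c2cc(OC)cc(OC)c2)[C@H](c2ccc(OC)cc2)O4)cc1
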